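Everything rests on opening dioxane ring B at the O3A–Ca bond (O3A: ring A oxygen meta to the formyl carbon; Ca: ring B carbon carrying arene ring C; Cb: its CH2O-bearing neighbour). Ca is benzylic and para to the ring C oxygen O4C, so acid turns a Ca carbinol into a quinone-methide-type cation that O3A traps; because this closure is reversible, the purchased Cb centre alone imposes the trans ring on either Ca epimer in one operation. The precursor is protocatechualdehyde etherified at O4A by (S)-Cb, with free O3A–H, a Ca hydroxyl and a 3-bromo-4-hydroxyphenyl ring C whose phenol and bromide later build cis ring D.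

Key step: step 10

Remark on the chemistry: 12, 13 and 14 are carried as both Ca epimers (their SMILES leave Ca undefined) because step 10 converges them; O4C is taken through step 10 as the free phenol, since it is released together with O3A–H in step 9 and is needed as such in step 15; Ce and Cd are the ring D carbons bearing ring E and CH2O.

Step 1
Reactants: 1 3,4-dihydroxybenzaldehyde
Product: 2 3-(allyloxy)-4-hydroxybenzaldehyde
Conditions: NaH (2.2 equiv), DMSO, 20 °C; allyl bromide (1.0 equiv), 20 °C; then 1 M HCl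
Reagents that add atoms: allyl bromide, C=CCBr
Why: Williamson etherification of the catechol dianion: the 4-phenoxide is delocalised into the para formyl group and is the poorer nucleophile, so one equivalent of allyl bromide should alkylate the 3-phenoxide and leave O4A free.

Step 2
Reactants: 3 methyl (4R)-2,2-dimethyl-1,3-dioxolane-4-carboxylate
Product: 4 methyl (2R)-2,3-dihydroxypropanoate
Conditions: p-toluenesulfonic acid monohydrate (TsOH·H2O, 5 mol %), MeOH, rt; NaHCO3, filter, concentrate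
Reagents that add atoms: none
Why: Acid-catalysed transketalisation to methanol cleaves the acetonide without touching the ester or the stereocentre.

Step 3
Reactants: 4 methyl (2R)-2,3-dihydroxypropanoate
Product: 5 methyl (2R)-2-hydroxy-3-[(triisopropylsilyl)oxy]propanoate
Conditions: TIPSCl (1.05 equiv), imidazole, CH2Cl2, 0 °C
Reagents that add atoms: triisopropylsilyl chloride, CC(C)[Si](Cl)(C(C)C)C(C)C
Why: Silylation with a bulky chlorosilane should select the primary hydroxyl over the hindered, ester-deactivated secondary one; no stereocentre is touched.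

Step 4
Reactants: 2 3-(allyloxy)-4-hydroxybenzaldehyde; 5 methyl (2R)-2-hydroxy-3-[(triisopropylsilyl)oxy]propanoate
Product: 6 methyl (2S)-2-[2-(allyloxy)-4-formylphenoxy]-3-[(triisopropylsilyl)oxy]propanoate
Conditions: PPh3, DIAD, THF, 0 °C → rt
Reagents that add atoms: none
Why: Mitsunobu reaction of an acidic para-formyl phenol with an α-hydroxy ester, in which SN2 displacement of the oxyphosphonium inverts C2 and so sets Cb as (S).

Step 5
Reactants: 6 methyl (2S)-2-[2-(allyloxy)-4-formylphenoxy]-3-[(triisopropylsilyl)oxy]propanoate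
Product: 7 methyl (2S)-2-[2-(allyloxy)-4-(dimethoxymethyl)phenoxy]-3-[(triisopropylsilyl)oxy]propanoate
Conditions: HC(OMe)3, MeOH, pyridinium p-toluenesulfonate (PPTS, 5 mol %), rt; Et3N quench
Reagents that add atoms: trimethyl orthoformate, COC(OC)OC; methanol, CO
Why: Acid-catalysed acetalisation with orthoformate as water scavenger masks the aryl aldehyde for the hydride and Grignard steps; it is placed after step 4 because an acetal para to a free phenol would be too labile to carry.

Step 6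
Reactants: 7 methyl (2S)-2-[2-(allyloxy)-4-(dimethoxymethyl)phenoxy]-3-[(triisopropylsilyl)oxy]propanoate
Product: 8 (2S)-2-[2-(allyloxy)-4-(dimethoxymethyl)phenoxy]-3-[(triisopropylsilyl)oxy]propanal
Conditions: iBu2AlH (DIBAL-H, 1.1 equiv), CH2Cl2, −78 °C; MeOH, then aqueous KNaC4H4O6 (potassium sodium tartrate); used crude at once
Reagents that add atoms: none
Why: DIBAL-H half-reduction of an α-oxygenated methyl ester stops at the stable tetrahedral aluminate at −78 °C and gives the aldehyde on work-up, with acetal, silyl ether and Cb untouched.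

Step 7
Reactants: 9 2-bromo-4-iodophenol
Product: 10 1-(allyloxy)-2-bromo-4-iodobenzene
Conditions: allyl bromide, K2CO3, acetone, reflux
Reagents that add atoms: allyl bromide, C=CCBr
Why: Williamson O-allylation of the phenol gives an ether that tolerates organomagnesium chemistry.

Step 8
Reactants: 10 1-(allyloxy)-2-bromo-4-iodobenzene; 8 (2S)-2-[2-(allyloxy)-4-(dimethoxymethyl)phenoxy]-3-[(triisopropylsilyl)oxy]propanal
Product: 12 (2S)-1-[4-(allyloxy)-3-bromophenyl]-2-[2-(allyloxy)-4-(dimethoxymethyl)phenoxy]-3-[(triisopropylsilyl)oxy]propan-1-ol (both C1 epimers), via arylmagnesium chloride 11 (not isolated)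
Conditions: 10 (1.3 equiv), iPrMgCl·LiCl (1.25 equiv), THF, −20 °C; then 8, THF, −78 → −30 °C; aqueous NH4Cl buffered to pH 8
Reagents that add atoms: none
Why: Iodine–magnesium exchange is selective for C–I over C–Br, and the aryl Grignard should add to the aldehyde (1,2-addition) faster than it enolises it, so Cb is kept while Ca, which step 10 resets, may form as a mixture.

Step 9
Reactants: 12 (2S)-1-[4-(allyloxy)-3-bromophenyl]-2-[2-(allyloxy)-4-(dimethoxymethyl)phenoxy]-3-[(triisopropylsilyl)oxy]propan-1-ol (both C1 epimers)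
Product: 14 4-{[(2S)-1-(3-bromo-4-hydroxyphenyl)-1-hydroxy-3-[(triisopropylsilyl)oxy]propan-2-yl]oxy}-3-hydroxybenzaldehyde (both Ca epimers), via bisphenol dimethyl acetal 13 (not isolated)
Conditions: Pd(PPh3)4 (5 mol %), morpholine, THF, rt; aqueous wash; then pyridinium p-toluenesulfonate (PPTS, 10 mol %), THF–H2O, rt
Reagents that add atoms: water, O
Why: Tsuji–Trost deallylation, in which zerovalent palladium ionises both aryl allyl ethers and morpholine traps the allyl groups while the aryl bromide is inert at room temperature, followed by mild acetal hydrolysis that does not ionise Ca.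

Step 10
Reactants: 14 4-{[(2S)-1-(3-bromo-4-hydroxyphenyl)-1-hydroxy-3-[(triisopropylsilyl)oxy]propan-2-yl]oxy}-3-hydroxybenzaldehyde (both Ca epimers)
Product: 15 (2S,3S)-3-(3-bromo-4-hydroxyphenyl)-2-{[(triisopropylsilyl)oxy]methyl}-2,3-dihydro-1,4-benzodioxine-6-carbaldehyde (trans ring B)
Conditions: TsOH·H2O (10 mol %), CH2Cl2 (0.01 M), 4 Å molecular sieves, rt until equilibrated; NaHCO3 quench
Reagents that add atoms: none
Why: TsOH protonates the Ca hydroxyl and water leaves with help from the para oxygen O4C, giving a para-hydroxybenzyl cation that is the O-protonated para-quinone methide of ring C. The closest known reaction type is the acid-promoted cyclisation of para-oxygenated 1-aryl-2-aryloxypropanol derivatives onto a neighbouring phenol to give trans-2-aryl-1,4-benzodioxanes. Ring B closes by 6-exo-trig attack of the free phenol oxygen O3A on the exocyclic carbon Ca. The new stereocentre Ca is controlled by Cb: C–O bond formation at Ca is reversible under the acid, so both Ca epimers of 14 and any cis product should drain into the half-chair with aryl and silyloxymethyl both pseudo-equatorial, which is the (2S,3S)-trans ring. The step needs trans over cis selectivity and O- over C-capture; the first is secured by thermodynamic control from the fixed (S)-Cb centre, the second by the proximity of O3A, the formyl group that deactivates the ring A carbons, and high dilution. Cb is not benzylic and cannot ionise, and catalytic anhydrous acid at room temperature should leave the TIPS ether, the aryl bromide and the aldehyde alone.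

Step 11
Reactants: 16 (2E)-3-(3,4-dihydroxyphenyl)prop-2-enoic acid (caffeic acid)
Product: 17 allyl (2E)-3-[3,4-bis(allyloxy)phenyl]prop-2-enoate
Conditions: allyl bromide (3.6 equiv), K2CO3 (4 equiv), DMF, 40 °C
Reagents that add atoms: allyl bromide, C=CCBr
Why: Exhaustive Williamson-type alkylation of both phenoxides and the carboxylate gives base-stable catechol ethers that can later be removed without acid.

Step 12
Reactants: 17 allyl (2E)-3-[3,4-bis(allyloxy)phenyl]prop-2-enoate
Product: 18 (2E)-3-[3,4-bis(allyloxy)phenyl]prop-2-en-1-ol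
Conditions: iBu2AlH (DIBAL-H, 2.5 equiv), CH2Cl2, −78 → −20 °C; aqueous KNaC4H4O6
Reagents that add atoms: none
Why: DIBAL-H 1,2-reduction of the α,β-unsaturated ester gives the (E)-allylic alcohol without conjugate reduction.

Step 13
Reactants: 18 (2E)-3-[3,4-bis(allyloxy)phenyl]prop-2-en-1-ol
Product: 19 [(2S,3S)-3-[3,4-bis(allyloxy)phenyl]oxiran-2-yl]methanol
Conditions: Ti(OiPr)4 (10 mol %), L-(+)-diisopropyl tartrate (12 mol %), tBuOOH (2 equiv, anhydrous in isooctane), 4 Å molecular sieves, CH2Cl2, −20 °C; cold aqueous NaOH/NaCl work-up; used without chromatography on acidic silica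
Reagents that add atoms: tert-butyl hydroperoxide, CC(C)(C)OO
Why: Sharpless asymmetric epoxidation, in which the L-(+)-tartrate titanium complex delivers oxygen to the face of the (E)-allylic alcohol that gives the (2S,3S)-epoxide (reagent control of Cd and the future Ce), while the allyl ether alkenes, not being allylic alcohols, stay untouched.

Step 14
Reactants: 19 [(2S,3S)-3-[3,4-bis(allyloxy)phenyl]oxiran-2-yl]methanol
Product: 20 {[(2S,3S)-3-[3,4-bis(allyloxy)phenyl]oxiran-2-yl]methoxy}triisopropylsilane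
Conditions: TIPSCl, imidazole, CH2Cl2, 0 °C → rt
Reagents that add atoms: triisopropylsilyl chloride, CC(C)[Si](Cl)(C(C)C)C(C)C
Why: Silylation of the primary alcohol under imidazole buffer protects the CH2O group in advance and removes the free hydroxyl that would allow Payne rearrangement in the next step.

Step 15
Reactants: 15 (2S,3S)-3-(3-bromo-4-hydroxyphenyl)-2-{[(triisopropylsilyl)oxy]methyl}-2,3-dihydro-1,4-benzodioxine-6-carbaldehyde; 20 {[(2S,3S)-3-[3,4-bis(allyloxy)phenyl]oxiran-2-yl]methoxy}triisopropylsilane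
Product: 21 (2S,3S)-3-[3-bromo-4-{[(1R,2S)-1-[3,4-bis(allyloxy)phenyl]-2-hydroxy-3-[(triisopropylsilyl)oxy]propyl]oxy}phenyl]-2-{[(triisopropylsilyl)oxy]methyl}-2,3-dihydro-1,4-benzodioxine-6-carbaldehyde
Conditions: Cs2CO3 (1.5 equiv), 20 (1.3 equiv), DMF, 70 °C
Reagents that add atoms: none
Why: Base-mediated SN2 opening of an aryl oxirane by the O4C phenoxide should go to the benzylic carbon, which is activated by the para oxygen of ring E while the other carbon is retarded by the adjacent CH2O group, with inversion, so Ce becomes (R) beside the untouched (S)-Cd (erythro).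

Step 16
Reactants: 21 (2S,3S)-3-[3-bromo-4-{[(1R,2S)-1-[3,4-bis(allyloxy)phenyl]-2-hydroxy-3-[(triisopropylsilyl)oxy]propyl]oxy}phenyl]-2-{[(triisopropylsilyl)oxy]methyl}-2,3-dihydro-1,4-benzodioxine-6-carbaldehyde
Product: 22 (2S,3S)-3-[(2R,3S)-2-[3,4-bis(allyloxy)phenyl]-3-{[(triisopropylsilyl)oxy]methyl}-2,3-dihydro-1,4-benzodioxin-6-yl]-2-{[(triisopropylsilyl)oxy]methyl}-2,3-dihydro-1,4-benzodioxine-6-carbaldehyde
Conditions: CuI (10 mol %), 3,4,7,8-tetramethyl-1,10-phenanthroline (20 mol %), Cs2CO3 (2 equiv), toluene, 100 °C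
Reagents that add atoms: none
Why: Ullmann-type C–O coupling with a monovalent copper catalyst closes six-membered ring D between the Cd alkoxide and the ortho bromide; no bond at Cd or Ce is broken, so the erythro pair is carried over as the cis (2R,3S) ring without any acid.

Step 17
Reactants: 22 (2S,3S)-3-[(2R,3S)-2-[3,4-bis(allyloxy)phenyl]-3-{[(triisopropylsilyl)oxy]methyl}-2,3-dihydro-1,4-benzodioxin-6-yl]-2-{[(triisopropylsilyl)oxy]methyl}-2,3-dihydro-1,4-benzodioxine-6-carbaldehyde
Product: 23 (2S,3S)-3-[(2R,3S)-2-(3,4-dihydroxyphenyl)-3-{[(triisopropylsilyl)oxy]methyl}-2,3-dihydro-1,4-benzodioxin-6-yl]-2-{[(triisopropylsilyl)oxy]methyl}-2,3-dihydro-1,4-benzodioxine-6-carbaldehyde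
Conditions: Pd(PPh3)4 (5 mol %), morpholine, THF, rt, under argon
Reagents that add atoms: none
Why: Tsuji–Trost deallylation with zerovalent palladium and morpholine frees the ring E catechol under near-neutral conditions before the enal exists, so no amine meets a Michael acceptor.

Step 18
Reactants: 23 (2S,3S)-3-[(2R,3S)-2-(3,4-dihydroxyphenyl)-3-{[(triisopropylsilyl)oxy]methyl}-2,3-dihydro-1,4-benzodioxin-6-yl]-2-{[(triisopropylsilyl)oxy]methyl}-2,3-dihydro-1,4-benzodioxine-6-carbaldehyde
Product: 24 (2E)-3-[(2S,3S)-3-[(2R,3S)-2-(3,4-dihydroxyphenyl)-3-{[(triisopropylsilyl)oxy]methyl}-2,3-dihydro-1,4-benzodioxin-6-yl]-2-{[(triisopropylsilyl)oxy]methyl}-2,3-dihydro-1,4-benzodioxin-6-yl]prop-2-enal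
Conditions: Ph3P=CHCHO (1.2 equiv), toluene, 80 °C, under argon
Reagents that add atoms: (triphenylphosphoranylidene)acetaldehyde, O=CC=P(c1ccccc1)(c1ccccc1)c1ccccc1
Why: Wittig olefination with the stabilised formylmethylene ylide should give the (E)-enal under neutral conditions that tolerate the free catechol and the silyl ethers, a small excess limiting a second homologation.

Step 19
Reactants: 24 (2E)-3-[(2S,3S)-3-[(2R,3S)-2-(3,4-dihydroxyphenyl)-3-{[(triisopropylsilyl)oxy]methyl}-2,3-dihydro-1,4-benzodioxin-6-yl]-2-{[(triisopropylsilyl)oxy]methyl}-2,3-dihydro-1,4-benzodioxin-6-yl]prop-2-enal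
Product: 25 (2E)-3-[(2S,3S)-3-[(2R,3S)-2-(3,4-dihydroxyphenyl)-3-(hydroxymethyl)-2,3-dihydro-1,4-benzodioxin-6-yl]-2-(hydroxymethyl)-2,3-dihydro-1,4-benzodioxin-6-yl]prop-2-enal (CNP0302404.1)
Conditions: HF·pyridine, pyridine, THF, 0 °C → rt
Reagents that add atoms: none
Why: Fluoride-driven Si–O cleavage with pyridine-buffered HF·pyridine removes both primary TIPS ethers without forming phenoxides or strong acid, so the enal and the cis ring D, whose Ce is benzylic and para to a phenol, should stay intact.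

Compound list
1 | 3,4-dihydroxybenzaldehyde | O=Cc1ccc(O)c(O)c1 | starting material
2 | 3-(allyloxy)-4-hydroxybenzaldehyde | O=Cc1ccc(O)c(OCC=C)c1 | intermediate
3 | methyl (4R)-2,2-dimethyl-1,3-dioxolane-4-carboxylate | COC(=O)[C@H]1COC(C)(C)O1 | starting material
4 | methyl (2R)-2,3-dihydroxypropanoate | COC(=O)[C@H](O)CO | intermediate
5 | methyl (2R)-2-hydroxy-3-[(triisopropylsilyl)oxy]propanoate | COC(=O)[C@H](O)CO[Si](C(C)C)(C(C)C)C(C)C | intermediate
6 | methyl (2S)-2-[2-(allyloxy)-4-formylphenoxy]-3-[(triisopropylsilyl)oxy]propanoate | COC(=O)[C@H](CO[Si](C(C)C)(C(C)C)C(C)C)Oc1ccc(C=O)cc1OCC=C | intermediate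
7 | methyl (2S)-2-[2-(allyloxy)-4-(dimethoxymethyl)phenoxy]-3-[(triisopropylsilyl)oxy]propanoate | COC(=O)[C@H](CO[Si](C(C)C)(C(C)C)C(C)C)Oc1ccc(C(OC)OC)cc1OCC=C | intermediate
8 | (2S)-2-[2-(allyloxy)-4-(dimethoxymethyl)phenoxy]-3-[(triisopropylsilyl)oxy]propanal | O=C[C@H](CO[Si](C(C)C)(C(C)C)C(C)C)Oc1ccc(C(OC)OC)cc1OCC=C | intermediate
9 | 2-bromo-4-iodophenol | Oc1ccc(I)cc1Br | starting material
10 | 1-(allyloxy)-2-bromo-4-iodobenzene | C=CCOc1ccc(I)cc1Br | intermediate
11 | [4-(allyloxy)-3-bromophenyl]magnesium chloride (LiCl complex, formed in the flask) | C=CCOc1ccc([Mg]Cl)cc1Br | intermediate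
12 | (2S)-1-[4-(allyloxy)-3-bromophenyl]-2-[2-(allyloxy)-4-(dimethoxymethyl)phenoxy]-3-[(triisopropylsilyl)oxy]propan-1-ol (both C1 epimers) | C=CCOc1cc(C(OC)OC)ccc1O[C@@H](CO[Si](C(C)C)(C(C)C)C(C)C)C(O)c1ccc(OCC=C)c(Br)c1 | intermediate
13 | 2-{[(2S)-1-(3-bromo-4-hydroxyphenyl)-1-hydroxy-3-[(triisopropylsilyl)oxy]propan-2-yl]oxy}-5-(dimethoxymethyl)phenol (both Ca epimers, formed in the flask) | COC(OC)c1ccc(O[C@@H](CO[Si](C(C)C)(C(C)C)C(C)C)C(O)c2ccc(O)c(Br)c2)c(O)c1 | intermediate
14 | 4-{[(2S)-1-(3-bromo-4-hydroxyphenyl)-1-hydroxy-3-[(triisopropylsilyl)oxy]propan-2-yl]oxy}-3-hydroxybenzaldehyde (both Ca epimers) | O=Cc1ccc(O[C@@H](CO[Si](C(C)C)(C(C)C)C(C)C)C(O)c2ccc(O)c(Br)c2)c(O)c1 | intermediate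
15 | (2S,3S)-3-(3-bromo-4-hydroxyphenyl)-2-{[(triisopropylsilyl)oxy]methyl}-2,3-dihydro-1,4-benzodioxine-6-carbaldehyde | O=Cc1ccc2c(c1)O[C@@H](c1ccc(O)c(Br)c1)[C@H](CO[Si](C(C)C)(C(C)C)C(C)C)O2 | intermediate
16 | (2E)-3-(3,4-dihydroxyphenyl)prop-2-enoic acid (caffeic acid) | OC(=O)/C=C/c1ccc(O)c(O)c1 | starting material
17 | allyl (2E)-3-[3,4-bis(allyloxy)phenyl]prop-2-enoate | C=CCOC(=O)/C=C/c1ccc(OCC=C)c(OCC=C)c1 | intermediate
18 | (2E)-3-[3,4-bis(allyloxy)phenyl]prop-2-en-1-ol | OC/C=C/c1ccc(OCC=C)c(OCC=C)c1 | intermediate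
19 | [(2S,3S)-3-[3,4-bis(allyloxy)phenyl]oxiran-2-yl]methanol | OC[C@@H]1O[C@H]1c1ccc(OCC=C)c(OCC=C)c1 | intermediate
20 | {[(2S,3S)-3-[3,4-bis(allyloxy)phenyl]oxiran-2-yl]methoxy}triisopropylsilane | CC(C)[Si](OC[C@@H]1O[C@H]1c1ccc(OCC=C)c(OCC=C)c1)(C(C)C)C(C)C | intermediate
21 | (2S,3S)-3-[3-bromo-4-{[(1R,2S)-1-[3,4-bis(allyloxy)phenyl]-2-hydroxy-3-[(triisopropylsilyl)oxy]propyl]oxy}phenyl]-2-{[(triisopropylsilyl)oxy]methyl}-2,3-dihydro-1,4-benzodioxine-6-carbaldehyde | O=Cc1ccc2c(c1)O[C@@H](c1ccc(O[C@@H]([C@@H](O)CO[Si](C(C)C)(C(C)C)C(C)C)c3ccc(OCC=C)c(OCC=C)c3)c(Br)c1)[C@H](CO[Si](C(C)C)(C(C)C)C(C)C)O2 | intermediate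
22 | (2S,3S)-3-[(2R,3S)-2-[3,4-bis(allyloxy)phenyl]-3-{[(triisopropylsilyl)oxy]methyl}-2,3-dihydro-1,4-benzodioxin-6-yl]-2-{[(triisopropylsilyl)oxy]methyl}-2,3-dihydro-1,4-benzodioxine-6-carbaldehyde | O=Cc1ccc2c(c1)O[C@@H](c1ccc3c(c1)O[C@@H](CO[Si](C(C)C)(C(C)C)C(C)C)[C@@H](c1ccc(OCC=C)c(OCC=C)c1)O3)[C@H](CO[Si](C(C)C)(C(C)C)C(C)C)O2 | intermediate
23 | (2S,3S)-3-[(2R,3S)-2-(3,4-dihydroxyphenyl)-3-{[(triisopropylsilyl)oxy]methyl}-2,3-dihydro-1,4-benzodioxin-6-yl]-2-{[(triisopropylsilyl)oxy]methyl}-2,3-dihydro-1,4-benzodioxine-6-carbaldehyde | O=Cc1ccc2c(c1)O[C@@H](c1ccc3c(c1)O[C@@H](CO[Si](C(C)C)(C(C)C)C(C)C)[C@@H](c1ccc(O)c(O)c1)O3)[C@H](CO[Si](C(C)C)(C(C)C)C(C)C)O2 | intermediate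
24 | (2E)-3-[(2S,3S)-3-[(2R,3S)-2-(3,4-dihydroxyphenyl)-3-{[(triisopropylsilyl)oxy]methyl}-2,3-dihydro-1,4-benzodioxin-6-yl]-2-{[(triisopropylsilyl)oxy]methyl}-2,3-dihydro-1,4-benzodioxin-6-yl]prop-2-enal | O=C/C=C/c1ccc2c(c1)O[C@@H](c1ccc3c(c1)O[C@@H](CO[Si](C(C)C)(C(C)C)C(C)C)[C@@H](c1ccc(O)c(O)c1)O3)[C@H](CO[Si](C(C)C)(C(C)C)C(C)C)O2 | intermediate
25 | (2E)-3-[(2S,3S)-3-[(2R,3S)-2-(3,4-dihydroxyphenyl)-3-(hydroxymethyl)-2,3-dihydro-1,4-benzodioxin-6-yl]-2-(hydroxymethyl)-2,3-dihydro-1,4-benzodioxin-6-yl]prop-2-enal | O=C/C=C/c1ccc2c(c1)O[C@@H](c1ccc3c(c1)O[C@@H](CO)[C@@H](c1ccc(O)c(O)c1)O3)[C@H](CO)O2 | target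

Total step count: 19. Longest linear sequence: 13 steps (steps 2, 3, 4, 5, 6, 8, 9, 10, 15, 16, 17, 18, 19).

Steps most likely to fail

Step 10. What may go wrong: proton loss from the Ca cation toward Cb (enol ether formation) and reprotonation would erode the Cb configuration, the thermodynamic bias toward trans may be incomplete, and intermolecular capture of the quinone methide would give oligomers. The fallback is a stereospecific closure that never ionises Ca; it sets out from 9 and 8 and comes back at 15. 2-Bromo-4-iodophenol 9 is silylated (TIPSCl, imidazole) to (2-bromo-4-iodophenoxy)triisopropylsilane F1. Iodine–magnesium exchange (iPrMgCl·LiCl, −20 °C) gives the arylmagnesium chloride F2, which is added to aldehyde 8 to give the carbinol epimers F3. Dess–Martin periodinane with NaHCO3 buffer gives the aryl ketone F4, and chelation-controlled reduction with Zn(BH4)2 in Et2O should give the erythro (1R,2S) alcohol F5. Pd(PPh3)4 and morpholine remove the ring A allyl ether to give the phenol acetal F6, and wet PPTS hydrolyses it to the phenol aldehyde F7. Intramolecular Mitsunobu etherification (PPh3, DIAD, THF, 0 °C) closes O3A–Ca by SN2 with inversion to the trans benzodioxane aryl silyl ether F8. K2CO3 in MeOH at rt then cleaves only the aryl silyl ether and gives 15.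

Step 15. What may go wrong: attack at the non-benzylic oxirane carbon, a sluggish opening by the hindered ortho-bromophenoxide that forces temperatures at which the configuration at Ce leaks, or silyl migration in the product alkoxide. The fallback uses the free epoxy alcohol and silylates afterwards; it sets out from 15 and 19 and comes back at 21. The phenoxide of 15 (aqueous NaOH, tBuOH, 60 °C, the conditions under which phenoxides open trans-3-arylglycidols at the benzylic carbon) opens 19 with inversion to the (1R,2S)-diol F9, in which no silyl group can migrate. TIPSCl and imidazole at 0 °C then silylate the primary hydroxyl selectively and give 21.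

Step 13. What may go wrong: Lewis acid opening of the electron-rich aryl oxirane on titanium during the reaction or work-up, with loss of material and of enantiomeric purity. The fallback forms the oxirane under basic conditions on the silyl ether; it sets out from 18 and comes back at 20. Alcohol 18 is silylated (TIPSCl, imidazole) to the (E)-cinnamyl silyl ether F10. Shi epoxidation (the L-fructose-derived diacetonide ketone catalyst, KHSO5, K2CO3 buffer near pH 10.5, MeCN–dimethoxymethane–H2O, 0 °C) should then give 20 directly. The dioxirane epoxidises the trans-disubstituted styrenyl alkene far faster than the terminal allyl ethers, the basic medium protects the product, and the catalyst (the enantiomer of the usual D-fructose-derived ketone) controls the face to give the (2S,3S) oxirane.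

Further compounds
F1 | step 10 | (2-bromo-4-iodophenoxy)triisopropylsilane | CC(C)[Si](Oc1ccc(I)cc1Br)(C(C)C)C(C)C
F2 | step 10 | {3-bromo-4-[(triisopropylsilyl)oxy]phenyl}magnesium chloride | CC(C)[Si](Oc1ccc([Mg]Cl)cc1Br)(C(C)C)C(C)C
F3 | step 10 | (2S)-1-{3-bromo-4-[(triisopropylsilyl)oxy]phenyl}-2-[2-(allyloxy)-4-(dimethoxymethyl)phenoxy]-3-[(triisopropylsilyl)oxy]propan-1-ol (both C1 epimers) | C=CCOc1cc(C(OC)OC)ccc1O[C@@H](CO[Si](C(C)C)(C(C)C)C(C)C)C(O)c1ccc(O[Si](C(C)C)(C(C)C)C(C)C)c(Br)c1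
F4 | step 10 | (2S)-1-{3-bromo-4-[(triisopropylsilyl)oxy]phenyl}-2-[2-(allyloxy)-4-(dimethoxymethyl)phenoxy]-3-[(triisopropylsilyl)oxy]propan-1-one | C=CCOc1cc(C(OC)OC)ccc1O[C@@H](CO[Si](C(C)C)(C(C)C)C(C)C)C(=O)c1ccc(O[Si](C(C)C)(C(C)C)C(C)C)c(Br)c1
F5 | step 10 | (1R,2S)-1-{3-bromo-4-[(triisopropylsilyl)oxy]phenyl}-2-[2-(allyloxy)-4-(dimethoxymethyl)phenoxy]-3-[(triisopropylsilyl)oxy]propan-1-ol | C=CCOc1cc(C(OC)OC)ccc1O[C@@H](CO[Si](C(C)C)(C(C)C)C(C)C)[C@H](O)c1ccc(O[Si](C(C)C)(C(C)C)C(C)C)c(Br)c1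
F6 | step 10 | 2-{[(1R,2S)-1-{3-bromo-4-[(triisopropylsilyl)oxy]phenyl}-1-hydroxy-3-[(triisopropylsilyl)oxy]propan-2-yl]oxy}-5-(dimethoxymethyl)phenol | COC(OC)c1ccc(O[C@@H](CO[Si](C(C)C)(C(C)C)C(C)C)[C@H](O)c2ccc(O[Si](C(C)C)(C(C)C)C(C)C)c(Br)c2)c(O)c1
F7 | step 10 | 4-{[(1R,2S)-1-{3-bromo-4-[(triisopropylsilyl)oxy]phenyl}-1-hydroxy-3-[(triisopropylsilyl)oxy]propan-2-yl]oxy}-3-hydroxybenzaldehyde | O=Cc1ccc(O[C@@H](CO[Si](C(C)C)(C(C)C)C(C)C)[C@H](O)c2ccc(O[Si](C(C)C)(C(C)C)C(C)C)c(Br)c2)c(O)c1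
F8 | step 10 | (2S,3S)-3-{3-bromo-4-[(triisopropylsilyl)oxy]phenyl}-2-{[(triisopropylsilyl)oxy]methyl}-2,3-dihydro-1,4-benzodioxine-6-carbaldehyde | O=Cc1ccc2c(c1)O[C@@H](c1ccc(O[Si](C(C)C)(C(C)C)C(C)C)c(Br)c1)[C@H](CO[Si](C(C)C)(C(C)C)C(C)C)O2
F9 | step 15 | (2S,3S)-3-[3-bromo-4-{[(1R,2S)-1-[3,4-bis(allyloxy)phenyl]-2,3-dihydroxypropyl]oxy}phenyl]-2-{[(triisopropylsilyl)oxy]methyl}-2,3-dihydro-1,4-benzodioxine-6-carbaldehyde | O=Cc1ccc2c(c1)O[C@@H](c1ccc(O[C@@H]([C@@H](O)CO)c3ccc(OCC=C)c(OCC=C)c3)c(Br)c1)[C@H](CO[Si](C(C)C)(C(C)C)C(C)C)O2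
F10 | step 13 | {[(2E)-3-[3,4-bis(allyloxy)phenyl]prop-2-en-1-yl]oxy}triisopropylsilane | CC(C)[Si](OC/C=C/c1ccc(OCC=C)c(OCC=C)c1)(C(C)C)C(C)C
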